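**Retrosynthetic overview**
- Polymatin A comes from the 8-angelate of the α-methylene-γ-lactone by late-stage C8 esterification and C9 desilylation. The α-methylene is installed last by Mannich aminomethylation and elimination on the saturated trans-fused lactone.
- The second (γ-lactone) ring is closed by oxidative lactonisation of a 1,4-diol. Its C6 carbinol is set by ketoreductase reduction of a macrocyclic enone, which funnels any C6 epimer mixture into one isomer.
- The first carbocyclic ring is closed last among the carbon frameworks. It is the 10-membered ring, formed by an intramolecular Nozaki–Hiyama–Kishi (NHK) coupling of the (E)-vinyl iodide (C5) with a C6 aldehyde (a lactol) after cross-metathesis (CM) has built the C1=C10 enoate.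
- The stereotriad is built as follows: C8 by Noyori hydrogenation, C7 by Fráter–Seebach anti-alkylation, C9 by asymmetric Morita–Baylis–Hillman (MBH). A temporary γ-lactone masks C6 and C12 until the NHK step.
- Building blocks are ethyl 4-(benzyloxy)-3-oxobutanoate, allyl bromide, hexafluoroisopropyl (HFIP) acrylate, and a vinyl-iodide diene made from pent-4-yn-1-ol.

Assumptions (one line each):
- The cupreidine-type MBH catalyst gives the (9S) sense with aldehyde 14, and a commercial ketoreductase panel contains an (R)-selective enzyme for the C6 ketone.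
- CM of the 1,1-disubstituted acrylate gives the thermodynamic tiglate-type E-enoate, with the ester trans to C2 (ring-cis C9/C2 on C1=C10), as in the target.

**Route**

**Step 1**
Reactants: 1 pent-4-yn-1-ol
Product: 2 (E)-5-iodo-4-methylpent-4-en-1-ol
Conditions: Me3Al, Cp2ZrCl2 (cat.), CH2Cl2, 0 °C→rt; then I2, THF, –30 °C
Reagents that add atoms: trimethylaluminium C[Al](C)C (adds CH3); iodine II (adds I)
Why: Negishi Zr-catalysed carboalumination is a syn methylalumination of the terminal alkyne, and iodinolysis gives the E-trisubstituted vinyl iodide (I cis to Me, trans to the chain).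

**Step 2**
Reactants: 2
Product: 3 (E)-5-iodo-4-methylpent-4-enal
Conditions: Dess–Martin periodinane (DMP), NaHCO3, CH2Cl2, 0 °C→rt
Reagents that add atoms: none
Why: DMP oxidation of a primary alcohol leaves the vinyl iodide intact.

**Step 3**
Reactants: 3
Product: 4 (E)-1-iodo-2-methylhexa-1,5-diene
Conditions: Ph3PCH3Br, KOtBu, THF, 0 °C; then 3, –78 °C→rt
Reagents that add atoms: methylenetriphenylphosphorane C=P(c1ccccc1)(c1ccccc1)c1ccccc1 (adds CH2)
Why: Wittig methylenation of the aldehyde gives the terminal alkene (future C1) with no effect on the E-vinyl iodide.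

**Step 4**
Reactants: 5 ethyl 4-(benzyloxy)-3-oxobutanoate
Product: 6 ethyl (S)-4-(benzyloxy)-3-hydroxybutanoate
Conditions: H2 (50 atm), RuCl2[(R)-BINAP] (0.1 mol%), EtOH, 50 °C
Reagents that add atoms: none
Why: Noyori asymmetric hydrogenation of the β-keto ester sets C8 (S) by catalyst control.

**Step 5**
Reactants: 6; 7 allyl bromide
Product: 8 ethyl (2R,3S)-2-allyl-4-(benzyloxy)-3-hydroxybutanoate
Conditions: LDA (2.3 equiv), THF, –30 °C; then 7, DMPU, –30→0 °C
Reagents that add atoms: none (7 is the reactant)
Why: Fráter–Seebach alkylation of the chelated lithium dianion occurs anti to the C8 substituent, giving the 7,8-anti product that matches the target (C7 R at this stage).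

**Step 6**
Reactants: 8
Product: 9 ethyl (2R,3S)-4-(benzyloxy)-3-hydroxy-2-(2-oxoethyl)butanoate
Conditions: OsO4 (2 mol%), NaIO4 (4 equiv), 2,6-lutidine, dioxane/H2O 3:1, 23 °C
Reagents that add atoms: sodium periodate [Na+].[O-]I(=O)(=O)=O (supplies the aldehyde O; OsO4 is catalytic and leaves no atoms)
Why: Lemieux–Johnson cleavage of the terminal alkene gives the C12 aldehyde, with no stereocentre touched.

**Step 7**
Reactants: 9
Product: 10 ethyl (2R,3S)-4-(benzyloxy)-3-hydroxy-2-(2-hydroxyethyl)butanoate
Conditions: NaBH4 (1 equiv), EtOH, 0 °C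
Reagents that add atoms: none
Why: Chemoselective aldehyde reduction; the ester survives at 0 °C.

**Step 8**
Reactants: 10
Product: 11 (3R)-3-[(1S)-2-(benzyloxy)-1-hydroxyethyl]oxolan-2-one
Conditions: TsOH·H2O (10 mol%), toluene, 40 °C
Reagents that add atoms: none
Why: Acid-catalysed γ-hydroxy ester lactonisation (loss of EtOH) gives a temporary "reversed" lactone that masks C6 (as acyl) and C12 (as alkoxy) without affecting the stereocentres.

**Step 9**
Reactants: 11
Product: 12 (3R)-3-[(1S)-2-(benzyloxy)-1-(triethylsilyloxy)ethyl]oxolan-2-one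
Conditions: TESCl, imidazole, DMF, 23 °C
Reagents that add atoms: chlorotriethylsilane CC[Si](Cl)(CC)CC (adds SiEt3)
Why: Silylation of the C8 hydroxyl; this TES group is later removed selectively in the presence of TBS.

**Step 10**
Reactants: 12
Product: 13 (3R)-3-[(1S)-2-hydroxy-1-(triethylsilyloxy)ethyl]oxolan-2-one
Conditions: H2 (1 atm), 10% Pd/C, EtOAc, 23 °C
Reagents that add atoms: none
Why: Hydrogenolysis of the benzyl ether is safe here because no alkene is yet present; the lactone and TES ether survive.

**Step 11**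
Reactants: 13
Product: 14 (2S)-2-(triethylsilyloxy)-2-[(3R)-2-oxooxolan-3-yl]acetaldehyde
Conditions: DMP, NaHCO3, CH2Cl2, 0→23 °C (used crude)
Reagents that add atoms: none
Why: Buffered DMP oxidation avoids epimerisation of the α-silyloxy aldehyde.

**Step 12**
Reactants: 14; 15 1,1,1,3,3,3-hexafluoropropan-2-yl acrylate
Product: 16 HFIP (3S,4S)-3-hydroxy-2-methylene-4-(triethylsilyloxy)-4-[(3R)-2-oxooxolan-3-yl]butanoate
Conditions: 15 (3 equiv), β-isocupreidine (β-ICD, 20 mol%), DMF, –55 °C, 5 d
Reagents that add atoms: none (15 is the reactant)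
Why: Hatakeyama asymmetric Morita–Baylis–Hillman reaction; the chiral catalyst controls the aldehyde face and sets C9 (S) syn to O8 in the zigzag.

**Step 13**
Reactants: 16
Product: 17 the C9 tert-butyldimethylsilyl ether of 16
Conditions: TBSOTf, 2,6-lutidine, CH2Cl2, –78→–40 °C
Reagents that add atoms: tert-butyldimethylsilyl triflate CC(C)(C)[Si](C)(C)OS(=O)(=O)C(F)(F)F (adds TBS)
Why: Protects the hindered allylic alcohol (O9) so it survives oxidation and later steps, and it differs from the TES at O8.

**Step 14**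
Reactants: 17
Product: 18 methyl (3S,4S)-3-(tert-butyldimethylsilyloxy)-2-methylene-4-(triethylsilyloxy)-4-[(3R)-2-oxooxolan-3-yl]butanoate
Conditions: MeOH, Et3N (5 equiv), DMAP (10 mol%), 23 °C
Reagents that add atoms: methanol CO (adds OCH3)
Why: The activated HFIP ester undergoes DMAP-catalysed methanolysis to the methyl ester, while the unactivated γ-lactone and the silyl ethers are untouched.

**Step 15**
Reactants: 18; 4
Product: 19 acyclic CM product. It is 18 with the C10 methylene replaced by =CH–CH2CH2–C(Me)=CHI: C10=C1 trisubstituted enoate with C2 cis to C9 (ester trans to C2), and (E)-vinyl iodide at C4=C5.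
Conditions: 4 (5 equiv), Hoveyda–Grubbs II (10 mol%), CH2Cl2, 40 °C
Reagents that add atoms: none (4 is the reactant)
Why: Cross-metathesis of the 1,1-disubstituted acrylate with a terminal olefin releases ethylene and gives the thermodynamic tiglate-type E-enoate, which is the required geometry.

**Step 16**
Reactants: 19
Product: 20 lactol (anomeric mixture, in equilibrium with the C6 aldehyde/C12 primary alcohol hydroxy-aldehyde) of 19
Conditions: DIBAL-H (1.1 equiv), toluene, –78 °C; Rochelle salt work-up
Reagents that add atoms: none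
Why: The lactone is far more electrophilic than the hindered conjugated ester at –78 °C, so it stops cleanly at the lactol, which unmasks the C6 aldehyde and C12 alcohol.

**Step 17**
Reactants: 20
Product: 21 macrocyclic diol (C6-epimer mixture): 10-membered carbocycle with 6-OH, 7-(2-hydroxyethyl), 8-OTES, 9-OTBS, 10-CO2Me, C1=C10 ring-cis (ester trans to C2), 4-Me, C4=C5 (E)
Conditions: CrCl2 (10 equiv), NiCl2 (5 mol%), DMF, 2 mM final concentration (syringe-pump addition), 23 °C
Reagents that add atoms: none
Why: Intramolecular Nozaki–Hiyama–Kishi vinylation of the aldehyde closes the ring at C5–C6; the C6 configuration is not relied on because steps 18–19 converge both epimers.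

**Step 18**
Reactants: 21
Product: 22 macrocyclic C6 enone (6-oxo analogue of 21, 12-OH free)
Conditions: activated MnO2 (30 equiv), CH2Cl2, 23 °C
Reagents that add atoms: none
Why: MnO2 oxidises the allylic secondary alcohol chemoselectively (not the saturated primary alcohol), destroying the C6 stereocentre so both epimers give one enone.

**Step 19**
Reactants: 22
Product: 23 (6R)-macrocyclic diol (6R,7S,8S,9S isomer of 21)
Conditions: ketoreductase (KRED, (R)-selective panel hit), NADP+ (cat.), iPrOH (20% v/v, cofactor recycling), KPi pH 7.0/DMSO 9:1, 30 °C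
Reagents that add atoms: none
Why: Enzymatic (NADPH-dependent) carbonyl reduction sets C6 (R) with the facial selectivity of the enzyme, giving the alcohol that closes to the trans-fused lactone.

**Step 20**
Reactants: 23
Product: 24 saturated trans-fused macrocyclic lactone (11,13-dihydro, TES/TBS ethers)
Conditions: TEMPO (20 mol%), PhI(OAc)2 (3 equiv), CH2Cl2, 23 °C
Reagents that add atoms: none
Why: TEMPO/BAIB oxidises the primary alcohol to the aldehyde, which closes onto the 6-OH as a γ-lactol that is oxidised to the lactone; all stereocentres are untouched.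

**Step 21**
Reactants: 24
Product: 25 α-(dimethylaminomethyl) lactone (Mannich base, C11 epimer mixture)
Conditions: LiHMDS (1.3 equiv), THF, –78 °C; then Me2N=CH2+ I– (3 equiv), –78→23 °C
Reagents that add atoms: Eschenmoser's salt C[N+](C)=C.[I-] (adds CH2NMe2)
Why: Regioselective lactone enolisation (the most acidic site) followed by Mannich aminomethylation; the new C11 centre is erased in the next step.

**Step 22**
Reactants: 25
Product: 26 the α-methylene lactone with C9-OTBS and C8-OTES
Conditions: MeI (excess), CH2Cl2, 23 °C; then sat. aq NaHCO3, 23 °C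
Reagents that add atoms: none (the methyl leaves as NMe3)
Why: Quaternisation followed by mild E1cB-type elimination of Me3N gives the exocyclic methylene.

**Step 23**
Reactants: 26
Product: 27 the C8 alcohol (TES removed; C9-OTBS retained)
Conditions: PPTS (0.3 equiv), MeOH/CH2Cl2 1:1, 0→23 °C
Reagents that add atoms: none
Why: Mildly acidic methanolysis cleaves the secondary TES ether selectively in the presence of the far more acid-stable TBS ether.

**Step 24**
Reactants: 27
Product: 28 the C8 angelate of 27 (C9-OTBS retained)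
Conditions: angelic acid, 2,4,6-Cl3C6H2COCl, Et3N, THF, 23 °C; then 27, DMAP, toluene, 50 °C
Reagents that add atoms: angelic acid C/C=C(/C)C(=O)O (adds the (Z)-2-methylbut-2-enoyl group)
Why: Yamaguchi esterification via the mixed anhydride esterifies the free C8-OH and largely retains the Z-alkene geometry; no stereocentre is altered.

**Step 25**
Reactants: 28
Product: 29 Polymatin A
Conditions: HF·pyridine, pyridine/THF, 0→23 °C
Reagents that add atoms: none
Why: Acidic fluoride desilylation frees the C9 alcohol without the base-mediated 8→9 acyl migration or angelate/α-methylene-lactone damage.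

**Compound list**
1 | pent-4-yn-1-ol | C#CCCCO | starting material
2 | (E)-5-iodo-4-methylpent-4-en-1-ol | OCCC/C(C)=C/I | intermediate
3 | (E)-5-iodo-4-methylpent-4-enal | O=CCC/C(C)=C/I | intermediate
4 | (E)-1-iodo-2-methylhexa-1,5-diene | C=CCC/C(C)=C/I | intermediate
5 | ethyl 4-(benzyloxy)-3-oxobutanoate | CCOC(=O)CC(=O)COCc1ccccc1 | starting material
6 | ethyl (S)-4-(benzyloxy)-3-hydroxybutanoate | CCOC(=O)C[C@H](O)COCc1ccccc1 | intermediate
7 | allyl bromide | C=CCBr | starting material
8 | ethyl (2R,3S)-2-allyl-4-(benzyloxy)-3-hydroxybutanoate | CCOC(=O)[C@H](CC=C)[C@H](O)COCc1ccccc1 | intermediate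
9 | ethyl (2R,3S)-4-(benzyloxy)-3-hydroxy-2-(2-oxoethyl)butanoate | CCOC(=O)[C@H](CC=O)[C@H](O)COCc1ccccc1 | intermediate
10 | ethyl (2R,3S)-4-(benzyloxy)-3-hydroxy-2-(2-hydroxyethyl)butanoate | CCOC(=O)[C@H](CCO)[C@H](O)COCc1ccccc1 | intermediate
11 | (3R)-3-[(1S)-2-(benzyloxy)-1-hydroxyethyl]oxolan-2-one | O=C2OCC[C@@H]2[C@H](O)COCc1ccccc1 | intermediate
12 | (3R)-3-[(1S)-2-(benzyloxy)-1-(triethylsilyloxy)ethyl]oxolan-2-one | O=C2OCC[C@@H]2[C@H](O[Si](CC)(CC)CC)COCc1ccccc1 | intermediate
13 | (3R)-3-[(1S)-2-hydroxy-1-(triethylsilyloxy)ethyl]oxolan-2-one | O=C2OCC[C@@H]2[C@H](O[Si](CC)(CC)CC)CO | intermediate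
14 | (2S)-2-(triethylsilyloxy)-2-[(3R)-2-oxooxolan-3-yl]acetaldehyde | O=C2OCC[C@@H]2[C@H](O[Si](CC)(CC)CC)C=O | intermediate
15 | 1,1,1,3,3,3-hexafluoropropan-2-yl acrylate | C=CC(=O)OC(C(F)(F)F)C(F)(F)F | starting material
16 | HFIP (3S,4S)-3-hydroxy-2-methylene-4-(triethylsilyloxy)-4-[(3R)-2-oxooxolan-3-yl]butanoate | O=C2OCC[C@@H]2[C@H](O[Si](CC)(CC)CC)[C@@H](O)C(=C)C(=O)OC(C(F)(F)F)C(F)(F)F | intermediate
17 | 16 with 3-OTBS | O=C2OCC[C@@H]2[C@H](O[Si](CC)(CC)CC)[C@@H](O[Si](C)(C)C(C)(C)C)C(=C)C(=O)OC(C(F)(F)F)C(F)(F)F | intermediate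
18 | methyl (3S,4S)-3-(tert-butyldimethylsilyloxy)-2-methylene-4-(triethylsilyloxy)-4-[(3R)-2-oxooxolan-3-yl]butanoate | O=C2OCC[C@@H]2[C@H](O[Si](CC)(CC)CC)[C@@H](O[Si](C)(C)C(C)(C)C)C(=C)C(=O)OC | intermediate
19 | acyclic CM product: C10=C1 E-enoate (C2 cis to C9), (E)-vinyl iodide | O=C2OCC[C@@H]2[C@H](O[Si](CC)(CC)CC)[C@@H](O[Si](C)(C)C(C)(C)C)/C(C(=O)OC)=C\CC/C(C)=C/I | intermediate
20 | lactol of 19 (anomeric mixture) | OC2OCC[C@@H]2[C@H](O[Si](CC)(CC)CC)[C@@H](O[Si](C)(C)C(C)(C)C)/C(C(=O)OC)=C\CC/C(C)=C/I | intermediate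
21 | macrocyclic 6,12-diol, C6 epimer mixture | OCC[C@@H]1[C@H](O[Si](CC)(CC)CC)[C@@H](O[Si](C)(C)C(C)(C)C)/C(C(=O)OC)=C\CC/C(C)=C/C1O | intermediate
22 | macrocyclic 6-ketone, 12-OH | OCC[C@@H]1[C@H](O[Si](CC)(CC)CC)[C@@H](O[Si](C)(C)C(C)(C)C)/C(C(=O)OC)=C\CC/C(C)=C/C1=O | intermediate
23 | (6R)-macrocyclic 6,12-diol | OCC[C@@H]1[C@H](O[Si](CC)(CC)CC)[C@@H](O[Si](C)(C)C(C)(C)C)/C(C(=O)OC)=C\CC/C(C)=C/[C@H]1O | intermediate
24 | saturated trans-fused macrolactone (11,13-dihydro), 8-OTES, 9-OTBS | O=C2C[C@@H]1[C@H](O[Si](CC)(CC)CC)[C@@H](O[Si](C)(C)C(C)(C)C)/C(C(=O)OC)=C\CC/C(C)=C/[C@H]1O2 | intermediate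
25 | 11-(dimethylaminomethyl) lactone (C11 epimer mixture) | O=C2C(CN(C)C)[C@@H]1[C@H](O[Si](CC)(CC)CC)[C@@H](O[Si](C)(C)C(C)(C)C)/C(C(=O)OC)=C\CC/C(C)=C/[C@H]1O2 | intermediate
26 | α-methylene lactone, 8-OTES, 9-OTBS | C=C1C(=O)O[C@@H]2/C=C(\C)CC/C=C(/C(=O)OC)[C@H](O[Si](C)(C)C(C)(C)C)[C@@H](O[Si](CC)(CC)CC)[C@@H]12 | intermediate
27 | 8-hydroxy, 9-OTBS α-methylene lactone | C=C1C(=O)O[C@@H]2/C=C(\C)CC/C=C(/C(=O)OC)[C@H](O[Si](C)(C)C(C)(C)C)[C@@H](O)[C@@H]12 | intermediate
28 | 8-angelate, 9-OTBS | C=C1C(=O)O[C@@H]2/C=C(\C)CC/C=C(/C(=O)OC)[C@H](O[Si](C)(C)C(C)(C)C)[C@@H](OC(=O)/C(C)=C\C)[C@@H]12 | intermediate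
29 | Polymatin A | C=C1C(=O)O[C@@H]2/C=C(\C)CC/C=C(/C(=O)OC)[C@H](O)[C@@H](OC(=O)/C(C)=C\C)[C@@H]12 | target

**Total step count:** 25 (3 for the vinyl-iodide diene 4, 22 on the main chain).
**Longest linear sequence:** 22 steps (5 → 29).

**Three steps most likely to fail, with fallbacks**
1. **Step 17 (macrocyclic NHK):** ring strain or poor reactivity of the lactol-derived aldehyde could give oligomers. Fallback: close the ring at C6–C7 instead by an intramolecular Cr-mediated allylation of an enal with a C13 allylic bromide (2-(bromomethyl)acrylate type), which forms the trans α-methylene lactone directly, using the same stereotriad (C7/C8/C9) building blocks.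
2. **Step 12 (asymmetric MBH on an α-silyloxy aldehyde):** catalyst control may be low or the sense mismatched. Fallback: drop the MBH/CM pair and instead couple the C9 aldehyde with a (Z)-α-bromoenoate (from a bromo-HWE) by intermolecular NHK, which forms C9–C10 and the C1=C10 enoate in one step. Any wrong C9 epimer is then corrected by oxidation/reduction.
3. **Step 19 (KRED reduction of the macrocyclic enone):** the enzyme may not accept this substrate, or C7 may epimerise α to the ketone. Fallback: abandon the enone funnel, separate the C6 epimers from step 17, and oxidise the primary alcohol to the acid. Close the lactone by Yamaguchi lactonisation of the correct epimer and by Mitsunobu lactonisation (SN2 inversion at C6) of the wrong one.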